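The cycloheptenone is cut at C1–C7. With C5 as a silyl enol ether (C5=C6) and a C2=C3 alkene, ring carbons C1–C7 form a cyclohepta-1,4-diene whose saturated bridge C4 carries the future CH2OH carbon (C13). This pattern, with vicinal quaternary C1 and tertiary C7, is the signature of a divinylcyclopropane Cope rearrangement. One thermal [3,3] shift of a cis-2,3-dialkenyl-2-siloxycyclopropane ester (ring C3, C4, C5) closes the seven-membered ring, sets C1 and C7, and leaves a regiodefined enol ether for C6 acetonylation. The precursor comes from nerol through an alkynyl ketone, whose (E)-enol ether is cyclopropanated asymmetrically before the alkyne is extended to the (E)-enyne arm.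

Key step: step 9

Conventions, assumption and design remarks
- Atom labels follow the target and are kept for all intermediates: C1 (quaternary, CH3 and side chain), C2, C3, C4 (bears C13), C5 (C=O), C6 (acetonyl), C7 (bears C8=C9–O).
- Target configuration: C1 S, C6 S, C7 S, CH(OOH) S. The C1 methyl and C8 are cis; the C6 acetonyl is trans to C8.
- Assumption: 2-methoxyallyl bromide 20 is taken as purchasable; otherwise it is made in one operation from 2-methoxypropene and N-bromosuccinimide.
- The two unsaturated arms must be cis on the enol ether. This geometry is secured by enolising an alkynyl ketone, where the slim alkynyl group favours it, and the alkyne is turned into the (E)-enyne only afterwards.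
- The enyne terminus is left unsilylated from step 8 on, because a C-silyl group would compete for fluoride in step 12.
- Compounds 13 and 16 are already cis-dialkenylcyclopropanes and are handled at or below room temperature.

Step 1
Reactants: 1 nerol
Product: 2 neryl chloride
Conditions: NCS, Me2S, CH2Cl2, −30 → 0 °C
Reagents that add atoms: N-chlorosuccinimide, O=C1CCC(=O)N1Cl
Why: Corey–Kim chlorination turns the primary allylic alcohol into the chloride by SN2 displacement of an alkoxysulfonium group under near-neutral conditions, so neither allylic transposition nor isomerisation of the (Z)-alkene is expected.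

Step 2
Reactants: 2 neryl chloride; 3 3-(trimethylsilyl)prop-2-ynal
Product: 5 racemic (5Z)-6,10-dimethyl-1-(trimethylsilyl)undeca-5,9-dien-1-yn-3-ol, via neryl barium chloride 4 (not isolated)
Conditions: BaI2, lithium biphenylide (2 equiv), THF, rt; then 2, −78 °C; then 3, −78 °C; aq NH4Cl
Reagents that add atoms: none
Why: Barbier-type carbonyl allylation with an allylic barium reagent, which unlike the magnesium, zinc, chromium or indium analogues reacts through its α-carbon and keeps its alkene geometry at −78 °C, should add the intact neryl unit 1,2 to the ynal; the new carbinol centre forms as a racemate and is erased in step 3.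

Step 3
Reactants: 5 propargylic alcohol
Product: 6 (5Z)-6,10-dimethyl-1-(trimethylsilyl)undeca-5,9-dien-1-yn-3-one
Conditions: Dess–Martin periodinane, NaHCO3, CH2Cl2, 0 °C → rt
Reagents that add atoms: none
Why: Dess–Martin oxidation of the secondary propargylic alcohol under bicarbonate buffering should give the ynone without enolising the doubly activated CH2 or moving the β,γ-alkene into conjugation.

Step 4
Reactants: 6 ynone
Product: 8 (3E,5Z)-silyl enol ether (TBSO on C5; alkenyl and alkynyl arms cis), via lithium (E)-enolate 7 (not isolated)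
Conditions: lithium 2,2,6,6-tetramethylpiperidide, THF, −78 °C; then TBSOTf, −78 °C; Et3N, pH 7 buffer
Reagents that add atoms: tert-butyldimethylsilyl trifluoromethanesulfonate, CC(C)(C)[Si](C)(C)OS(=O)(=O)C(F)(F)F
Why: Kinetic enolisation by a hindered lithium amide runs through a closed six-membered transition state in which, because the alkynyl group on the carbonyl is sterically minimal (as an ester alkoxy group is), the α-alkenyl substituent turns away from the amide, so the (E)-O-enolate with alkenyl and alkynyl cis should dominate and is trapped on oxygen by the silyl triflate before any equilibration.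

Step 5
Reactants: 8 silyl enol ether; 9 ethyl diazoacetate
Product: 10 ethyl (1S,2R,3S)-2-(TBSO)-3-[(1Z)-2,6-dimethylhepta-1,5-dien-1-yl]-2-[(trimethylsilyl)ethynyl]cyclopropane-1-carboxylate
Conditions: CuOTf·0.5C6H6 (5 mol%), (R,R)-tBu-box (6 mol%), CH2Cl2, 0 °C → rt, 9 added slowly; chromatography
Reagents that add atoms: none
Why: Copper–bis(oxazoline)-catalysed asymmetric cyclopropanation of a silyl enol ether with a diazoacetate: the electrophilic copper carbene should add stereospecifically to the most electron-rich alkene (the siloxy-substituted one, the others being hindered trisubstituted alkenes and a silyl-capped alkyne), so the two arms stay cis, the ester takes the less crowded face beside OTBS and H, and the ligand selects the enol ether face and thereby sets all three ring stereocentres, the ligand antipode being chosen by analogy with the sense known for terminal alkenes and any minor diastereomer being removed by chromatography of this robust compound.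

Step 6
Reactants: 10 silylalkynyl cyclopropane
Product: 11 ethyl (1S,2R,3S)-2-(TBSO)-3-[(1Z)-2,6-dimethylhepta-1,5-dien-1-yl]-2-ethynylcyclopropane-1-carboxylate
Conditions: K2CO3, EtOH, 0 °C → rt
Reagents that add atoms: none
Why: Carbonate-catalysed protodesilylation of the alkynyl–SiMe3 bond in ethanol is fast and selective, the tertiary TBS ether and the ethyl ester (ethanol makes transesterification degenerate) being untouched and no stereocentre being affected.

Step 7
Reactants: 11 ethynyl cyclopropane
Product: 13 (E)-iodoalkene (C5 bears CH=CHI), via alkenylzirconocene chloride 12 (not isolated)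
Conditions: Cp2Zr(H)Cl, THF, 0 °C → rt; then I2, −78 → 0 °C
Reagents that add atoms: iodine, II
Why: Hydrozirconation with the Schwartz reagent adds Zr–H syn and anti-Markovnikov to the terminal alkyne much faster than it attacks the ester or the trisubstituted alkenes, and iodinolysis of the C–Zr bond with retention should give the (E)-iodoalkene.

Step 8
Reactants: 13 (E)-iodoalkene; 14 ethynylmagnesium bromide
Product: 16 ethyl (1S,2R,3S)-2-[(1E)-but-1-en-3-yn-1-yl]-2-(TBSO)-3-[(1Z)-2,6-dimethylhepta-1,5-dien-1-yl]cyclopropane-1-carboxylate, via ethynylzinc bromide 15 (not isolated)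
Conditions: 14, ZnBr2, THF, 0 °C; then 13, Pd(PPh3)4 (5 mol%), 0 °C → rt; cold work-up
Reagents that add atoms: none
Why: Negishi coupling of the alkenyl iodide with ethynylzinc bromide at or below room temperature retains the (E) geometry, tolerates the ester and delivers the terminal enyne directly, so the cis-dialkenylcyclopropane is completed without heating.

Step 9
Reactants: 16 cis-dialkenylcyclopropane ester
Product: 17 ethyl (1S,4R,5S)-2-(TBSO)-4-ethynyl-5-methyl-5-(4-methylpent-3-en-1-yl)cyclohepta-2,6-diene-1-carboxylate
Conditions: toluene (0.02 M, degassed), BHT (trace), 80–100 °C, base-washed sealed vessel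
Reagents that add atoms: none
Why: On heating, the cis-1,2-dialkenylcyclopropane should undergo a concerted [3,3]-sigmatropic (Cope) shift through the boat transition state in which both alkene arms lie over the three-membered ring, C1–C7 forming while the strained C3–C5 bond, weakened by the C5 siloxy donor, breaks to leave the C2=C3 alkene and the C5=C6 silyl enol ether. The closest known reaction is the divinylcyclopropane–cycloheptadiene rearrangement of 2-siloxy-1,2-dialkenylcyclopropanes, as met in carbenoid cyclopropanation/Cope (formal 4+3) sequences that build quaternary centres. The seven-membered ring is closed by ring expansion, the two alkene termini bonding suprafacially end to end inside the boat while C4 remains the saturated bridge, so both ring alkenes are necessarily cis. C1 is set by the (Z) geometry of the nerol-derived alkene (chain inside, methyl outside the boat) and C7 by the (E) geometry of the enyne (ethynyl outside), which places the methyl group and C8 cis, and the absolute sense follows from the C3/C5 configuration fixed in step 5. The step needs the pericyclic path to outrun heterolysis of the donor–acceptor C4–C5 bond and [1,3] shifts; the cis arrangement of the arms, the ester trans to them (only H points into the boat), a non-polar solvent and acid-free glass should secure this, while the inward chain merely raises the temperature required.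

Step 10
Reactants: 17 cycloheptadiene ester
Product: 18 primary alcohol (C13 as CH2OH; C5 silyl enol ether kept)
Conditions: iBu2AlH (2.5 equiv), CH2Cl2, −78 °C; aq potassium sodium tartrate
Reagents that add atoms: none
Why: Ester reduction with DIBAL-H at −78 °C should give the primary alcohol while the silyl enol ether (which masks the C5 ketone), the terminal alkyne and the alkenes are inert to the hydride; the C4 centre is carried through and is removed in step 13.

Step 11
Reactants: 18 primary alcohol
Product: 19 bis-silyl ether (C13–OTBS and C5 enol OTBS)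
Conditions: TBSCl, imidazole, DMF, 0 °C → rt
Reagents that add atoms: tert-butyldimethylsilyl chloride, CC(C)(C)[Si](C)(C)Cl
Why: Imidazole-mediated silylation protects the primary alcohol as its TBS ether without forming an alkoxide, so no silyl transfer from the enol ether can start.

Step 12
Reactants: 19 bis-silyl ether; 20 2-methoxyallyl bromide
Product: 23 C6-acetonyl β,γ-unsaturated ketone, via TAS enolate 21 (not isolated), via methoxyallyl ketone 22 (not isolated)
Conditions: (Me2N)3S+ Me3SiF2− (TASF, 1.05 equiv), THF, −78 °C; then 20 (3 equiv), −78 → −30 °C; then aq oxalic acid, THF, rt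
Reagents that add atoms: water, O
Why: Fluoride-promoted regiospecific alkylation of a silyl enol ether: the enol O–Si bond is cleaved far faster than the primary alkyl O–Si bond, the naked C5–C6 enolate should be captured at C6 by the reactive allylic bromide (an acetonyl equivalent) before proton transfer from C4 can scramble it, attack opposite the C7 ethynyl group sets C6 trans to C8, and the acidic work-up hydrolyses the methyl enol ether to the methyl ketone.

Step 13
Reactants: 23 β,γ-unsaturated ketone
Product: 24 conjugated enone (C3=C4)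
Conditions: DBU (0.2 equiv), CH2Cl2, 0 °C → rt
Reagents that add atoms: none
Why: Base-catalysed isomerisation of the β,γ-unsaturated ketone through the C4 dienolate (reprotonation at C2) should give the conjugated trisubstituted enone as the thermodynamic sink, and the same reversible enolisation lets C6 settle trans to C7.

Step 14
Reactants: 24 conjugated enone
Product: 26 potassium (E)-alkenyltrifluoroborate, via alkenyl pinacolboronate 25 (not isolated)
Conditions: HBpin (3 equiv), Cy2BH (5 mol%), THF, 0 °C → rt; then aq KHF2, MeOH, rt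
Reagents that add atoms: pinacolborane, [H]B1OC(C)(C)C(C)(C)O1; potassium hydrogen difluoride, [K+].[F-].F
Why: Dialkylborane-catalysed hydroboration with pinacolborane adds B–H syn and anti-Markovnikov to the terminal alkyne to give the (E)-alkenylboronate, pinacolborane itself being unreactive towards ketones, enones and trisubstituted alkenes without a metal catalyst, and KHF2 then converts the boronate into the stable trifluoroborate.

Step 15
Reactants: 26 alkenyltrifluoroborate; 27 3-methylbut-2-enoic acid
Product: 28 (E)-enol ester (C13 still OTBS)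
Conditions: 27 (3 equiv), CuBr (10 mol%), DMAP (0.2 equiv), 4 Å MS, O2 (1 atm), ClCH2CH2Cl, 40–60 °C
Reagents that add atoms: none
Why: Chan–Lam-type copper-catalysed oxidative C–O coupling of an alkenyltrifluoroborate with a carboxylic acid should form the enol ester with retention of the (E) geometry under mild conditions that the enone and the 1,4-diketone tolerate, the silyl ether preventing acyl transfer to C13–OH.

Step 16
Reactants: 28 silyl-protected enol ester
Product: 29 hydroxymethyl enone
Conditions: HF·pyridine, pyridine, THF, 0 °C → rt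
Reagents that add atoms: none
Why: Pyridine-buffered HF·pyridine removes the primary TBS ether (fluoride-driven desilylation) without cleaving the enol ester or cyclising the 1,4-diketone.

Step 17
Reactants: 29 hydroxymethyl enone
Product: 30 target CNP0216745.1
Conditions: O2, visible light, tetraphenylporphyrin (cat.), CH2Cl2, −20 °C; preparative HPLC
Reagents that add atoms: oxygen, O=O
Why: Schenck ene reaction: singlet oxygen should attack the isolated electron-rich trisubstituted alkene far faster than the enone, enoate or enol ester alkenes and, by abstraction of a methyl hydrogen, give the secondary allylic hydroperoxide with the isopropenyl group; the new stereocentre is too remote for substrate control, so the (S)-epimer is expected together with the (R)-epimer and the tertiary regioisomer and has to be isolated by HPLC.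

Compound list
1 | nerol, (2Z)-3,7-dimethylocta-2,6-dien-1-ol | CC(C)=CCC/C(C)=C\CO | starting material
2 | neryl chloride, (2Z)-1-chloro-3,7-dimethylocta-2,6-diene | CC(C)=CCC/C(C)=C\CCl | intermediate
3 | 3-(trimethylsilyl)prop-2-ynal | C[Si](C)(C)C#CC=O | starting material
4 | [(2Z)-3,7-dimethylocta-2,6-dien-1-yl]barium chloride | CC(C)=CCC/C(C)=C\C[Ba]Cl | intermediate (not isolated)
5 | (5Z)-6,10-dimethyl-1-(trimethylsilyl)undeca-5,9-dien-1-yn-3-ol, racemic at C3 | CC(C)=CCC/C(C)=C\CC(O)C#C[Si](C)(C)C | intermediate
6 | (5Z)-6,10-dimethyl-1-(trimethylsilyl)undeca-5,9-dien-1-yn-3-one | CC(C)=CCC/C(C)=C\CC(=O)C#C[Si](C)(C)C | intermediate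
7 | lithium (3E,5Z)-6,10-dimethyl-1-(trimethylsilyl)undeca-3,5,9-trien-1-yn-3-olate | CC(C)=CCC/C(C)=C\C=C(/C#C[Si](C)(C)C)O[Li] | intermediate (not isolated)
8 | tert-butyl{[(3E,5Z)-6,10-dimethyl-1-(trimethylsilyl)undeca-3,5,9-trien-1-yn-3-yl]oxy}dimethylsilane | CC(C)=CCC/C(C)=C\C=C(/C#C[Si](C)(C)C)O[Si](C)(C)C(C)(C)C | intermediate
9 | ethyl diazoacetate | CCOC(=O)C=[N+]=[N-] | starting material
10 | ethyl (1S,2R,3S)-2-[(tert-butyldimethylsilyl)oxy]-3-[(1Z)-2,6-dimethylhepta-1,5-dien-1-yl]-2-[(trimethylsilyl)ethynyl]cyclopropane-1-carboxylate | CCOC(=O)[C@H]1[C@H](/C=C(/C)CCC=C(C)C)[C@]1(O[Si](C)(C)C(C)(C)C)C#C[Si](C)(C)C | intermediate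
11 | ethyl (1S,2R,3S)-2-[(tert-butyldimethylsilyl)oxy]-3-[(1Z)-2,6-dimethylhepta-1,5-dien-1-yl]-2-ethynylcyclopropane-1-carboxylate | CCOC(=O)[C@H]1[C@H](/C=C(/C)CCC=C(C)C)[C@]1(O[Si](C)(C)C(C)(C)C)C#C | intermediate
12 | (E)-alkenylzirconocene chloride from syn addition of Cp2Zr(H)Cl to the ethynyl group of 11 (ring configuration as in 11) | CCOC(=O)[C@H]1[C@H](/C=C(/C)CCC=C(C)C)[C@]1(O[Si](C)(C)C(C)(C)C)/C=C/[Zr](Cl)(C2C=CC=C2)C2C=CC=C2 | intermediate (not isolated)
13 | ethyl (1S,2R,3S)-2-[(tert-butyldimethylsilyl)oxy]-3-[(1Z)-2,6-dimethylhepta-1,5-dien-1-yl]-2-[(E)-2-iodoethenyl]cyclopropane-1-carboxylate | CCOC(=O)[C@H]1[C@H](/C=C(/C)CCC=C(C)C)[C@]1(O[Si](C)(C)C(C)(C)C)/C=C/I | intermediate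
14 | ethynylmagnesium bromide | C#C[Mg]Br | starting material
15 | ethynylzinc bromide | C#C[Zn]Br | intermediate (not isolated)
16 | ethyl (1S,2R,3S)-2-[(1E)-but-1-en-3-yn-1-yl]-2-[(tert-butyldimethylsilyl)oxy]-3-[(1Z)-2,6-dimethylhepta-1,5-dien-1-yl]cyclopropane-1-carboxylate (cis-dialkenyl, ester trans) | CCOC(=O)[C@H]1[C@H](/C=C(/C)CCC=C(C)C)[C@]1(O[Si](C)(C)C(C)(C)C)/C=C/C#C | intermediate
17 | ethyl (1S,4R,5S)-2-[(tert-butyldimethylsilyl)oxy]-4-ethynyl-5-methyl-5-(4-methylpent-3-en-1-yl)cyclohepta-2,6-diene-1-carboxylate | CCOC(=O)[C@H]1C=C[C@](C)(CCC=C(C)C)[C@@H](C#C)C=C1O[Si](C)(C)C(C)(C)C | intermediate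
18 | [(1R,4R,5S)-2-[(tert-butyldimethylsilyl)oxy]-4-ethynyl-5-methyl-5-(4-methylpent-3-en-1-yl)cyclohepta-2,6-dien-1-yl]methanol | CC(C)=CCC[C@@]1(C)C=C[C@H](CO)C(O[Si](C)(C)C(C)(C)C)=C[C@@H]1C#C | intermediate
19 | tert-butyl{[(1R,4R,5S)-2-[(tert-butyldimethylsilyl)oxy]-4-ethynyl-5-methyl-5-(4-methylpent-3-en-1-yl)cyclohepta-2,6-dien-1-yl]methoxy}dimethylsilane | CC(C)=CCC[C@@]1(C)C=C[C@H](CO[Si](C)(C)C(C)(C)C)C(O[Si](C)(C)C(C)(C)C)=C[C@@H]1C#C | intermediate
20 | 2-methoxyallyl bromide, 3-bromo-2-methoxyprop-1-ene | COC(=C)CBr | starting material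
21 | tris(dimethylamino)sulfonium C5–C6 enolate of the C13 TBS ether (ring configuration as in 19) | CC(C)=CCC[C@@]1(C)C=C[C@H](CO[Si](C)(C)C(C)(C)C)C([O-])=C[C@@H]1C#C.CN(C)[S+](N(C)C)N(C)C | intermediate (not isolated)
22 | (2R,5S,6R,7S)-2-{[(tert-butyldimethylsilyl)oxy]methyl}-6-ethynyl-7-(2-methoxyprop-2-en-1-yl)-5-methyl-5-(4-methylpent-3-en-1-yl)cyclohept-3-en-1-one | CC(C)=CCC[C@@]1(C)C=C[C@H](CO[Si](C)(C)C(C)(C)C)C(=O)[C@@H](CC(=C)OC)[C@@H]1C#C | intermediate (not isolated)
23 | (2R,5S,6R,7S)-2-{[(tert-butyldimethylsilyl)oxy]methyl}-6-ethynyl-5-methyl-5-(4-methylpent-3-en-1-yl)-7-(2-oxopropyl)cyclohept-3-en-1-one | CC(C)=CCC[C@@]1(C)C=C[C@H](CO[Si](C)(C)C(C)(C)C)C(=O)[C@@H](CC(C)=O)[C@@H]1C#C | intermediate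
24 | (5S,6S,7S)-2-{[(tert-butyldimethylsilyl)oxy]methyl}-6-ethynyl-5-methyl-5-(4-methylpent-3-en-1-yl)-7-(2-oxopropyl)cyclohept-2-en-1-one | CC(C)=CCC[C@@]1(C)CC=C(CO[Si](C)(C)C(C)(C)C)C(=O)[C@@H](CC(C)=O)[C@@H]1C#C | intermediate
25 | (5S,6S,7S)-2-{[(tert-butyldimethylsilyl)oxy]methyl}-5-methyl-5-(4-methylpent-3-en-1-yl)-7-(2-oxopropyl)-6-[(E)-2-(4,4,5,5-tetramethyl-1,3,2-dioxaborolan-2-yl)ethenyl]cyclohept-2-en-1-one | CC(C)=CCC[C@@]1(C)CC=C(CO[Si](C)(C)C(C)(C)C)C(=O)[C@@H](CC(C)=O)[C@@H]1/C=C/B1OC(C)(C)C(C)(C)O1 | intermediate (not isolated)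
26 | potassium trifluoro{(E)-2-[(1S,2S,7S)-5-{[(tert-butyldimethylsilyl)oxy]methyl}-2-methyl-2-(4-methylpent-3-en-1-yl)-6-oxo-7-(2-oxopropyl)cyclohept-4-en-1-yl]ethenyl}borate | CC(C)=CCC[C@@]1(C)CC=C(CO[Si](C)(C)C(C)(C)C)C(=O)[C@@H](CC(C)=O)[C@@H]1/C=C/[B-](F)(F)F.[K+] | intermediate
27 | 3-methylbut-2-enoic acid | CC(C)=CC(=O)O | starting material
28 | (E)-2-[(1S,2S,7S)-5-{[(tert-butyldimethylsilyl)oxy]methyl}-2-methyl-2-(4-methylpent-3-en-1-yl)-6-oxo-7-(2-oxopropyl)cyclohept-4-en-1-yl]ethenyl 3-methylbut-2-enoate | CC(C)=CCC[C@@]1(C)CC=C(CO[Si](C)(C)C(C)(C)C)C(=O)[C@@H](CC(C)=O)[C@@H]1/C=C/OC(=O)C=C(C)C | intermediate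
29 | (E)-2-[(1S,2S,7S)-5-(hydroxymethyl)-2-methyl-2-(4-methylpent-3-en-1-yl)-6-oxo-7-(2-oxopropyl)cyclohept-4-en-1-yl]ethenyl 3-methylbut-2-enoate | CC(C)=CCC[C@@]1(C)CC=C(CO)C(=O)[C@@H](CC(C)=O)[C@@H]1/C=C/OC(=O)C=C(C)C | intermediate
30 | (E)-2-[(1S,2S,7S)-2-[(3S)-3-hydroperoxy-4-methylpent-4-en-1-yl]-5-(hydroxymethyl)-2-methyl-6-oxo-7-(2-oxopropyl)cyclohept-4-en-1-yl]ethenyl 3-methylbut-2-enoate | C=C(C)[C@H](CC[C@@]1(C)CC=C(CO)C(=O)[C@@H](CC(C)=O)[C@@H]1/C=C/OC(=O)C=C(C)C)OO | target

Total step count: 17. Longest linear sequence: 17 steps (1 to 30); 3, 9, 14, 20 and 27 are purchased.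

Steps most likely to fail

1. Step 9 (key step). At the temperature that the inward-pointing chain demands, heterolytic opening of the donor–acceptor C4–C5 bond or a [1,3] shift to a cyclopentene may compete with the concerted shift, and reversible opening would erode the ring configuration. The fallback sets out from 11 and removes the acceptor before the rearrangement. iBu2AlH (CH2Cl2, −78 °C) should give the cyclopropylmethanol F1 and TBSCl/imidazole its silyl ether F2. Cp2Zr(H)Cl followed by I2 should then give the (E)-iodoalkene F3, and Negishi coupling with ethynylzinc bromide (Pd(PPh3)4) the acceptor-free cis-dialkenylcyclopropane F4. Heating F4 in toluene should bring about the same [3,3] shift, now without a heterolytic channel, and give 19 directly, where the route is rejoined (steps 10 and 11 fall away).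

2. Step 5. Carbene transfer to the remote trisubstituted alkene, or weak discrimination between the two faces of the enol ether, may leave 10 impure or of low enantiomeric purity. The fallback sets out from 8. Cyclopropanation with 9 under an achiral catalyst (Rh2(OAc)4 or Cu(acac)2, CH2Cl2, slow addition) should give the racemate, that is 10 together with its enantiomer F5. The two are parted by preparative chromatography on a chiral stationary phase at this robust stage, and 10 re-enters the route at step 6.

3. Step 17. Oxygen attacks the remote alkene without facial control and also abstracts hydrogen from the chain CH2, so the wanted epimer may not separate from its isomers. The fallback sets out from 28 and does the photooxygenation before desilylation, which should give the silyl-protected hydroperoxide F6 mixed with its epimer. The enantiopure enol ether (1R,2S)-trans-2-phenylcyclohexyl 2-propenyl ether F8 is made from commercial (1R,2S)-trans-2-phenylcyclohexanol via its acetate F7 (Ac2O, pyridine) and Tebbe methylenation (Cp2Ti(μ-Cl)(μ-CH2)AlMe2). Treating the hydroperoxide mixture with F8 and pyridinium p-toluenesulfonate in CH2Cl2 should give diastereomeric peroxyketals that carry a stereodefined group next to the peroxide and separate on silica. The (S)-peroxyketal F9 is then unmasked with AcOH/THF/H2O and desilylated with HF·pyridine to give 30.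

Further compounds
F1 | step 9 | cyclopropylmethanol from reduction of 11 (C13 as CH2OH; ring configuration as in 11) | OC[C@H]1[C@H](/C=C(/C)CCC=C(C)C)[C@]1(O[Si](C)(C)C(C)(C)C)C#C
F2 | step 9 | TBS ether of F1 | CC(C)(C)[Si](C)(C)OC[C@H]1[C@H](/C=C(/C)CCC=C(C)C)[C@]1(O[Si](C)(C)C(C)(C)C)C#C
F3 | step 9 | (E)-iodoalkene from F2 | CC(C)(C)[Si](C)(C)OC[C@H]1[C@H](/C=C(/C)CCC=C(C)C)[C@]1(O[Si](C)(C)C(C)(C)C)/C=C/I
F4 | step 9 | acceptor-free cis-dialkenylcyclopropane with the (E)-but-1-en-3-ynyl arm | CC(C)(C)[Si](C)(C)OC[C@H]1[C@H](/C=C(/C)CCC=C(C)C)[C@]1(O[Si](C)(C)C(C)(C)C)/C=C/C#C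
F5 | step 5 | enantiomer of 10, ethyl (1R,2S,3R)-2-[(tert-butyldimethylsilyl)oxy]-3-[(1Z)-2,6-dimethylhepta-1,5-dien-1-yl]-2-[(trimethylsilyl)ethynyl]cyclopropane-1-carboxylate | CCOC(=O)[C@@H]1[C@@H](/C=C(/C)CCC=C(C)C)[C@@]1(O[Si](C)(C)C(C)(C)C)C#C[Si](C)(C)C
F6 | step 17 | C13 TBS ether of 30 | C=C(C)[C@H](CC[C@@]1(C)CC=C(CO[Si](C)(C)C(C)(C)C)C(=O)[C@@H](CC(C)=O)[C@@H]1/C=C/OC(=O)C=C(C)C)OO
F7 | step 17 | (1R,2S)-trans-2-phenylcyclohexyl acetate | CC(=O)O[C@@H]1CCCC[C@H]1c1ccccc1
F8 | step 17 | (1R,2S)-trans-2-phenylcyclohexyl 2-propenyl ether | C=C(C)O[C@@H]1CCCC[C@H]1c1ccccc1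
F9 | step 17 | peroxyketal of F6 with F8 | C=C(C)[C@H](CC[C@@]1(C)CC=C(CO[Si](C)(C)C(C)(C)C)C(=O)[C@@H](CC(C)=O)[C@@H]1/C=C/OC(=O)C=C(C)C)OOC(C)(C)O[C@@H]1CCCC[C@H]1c1ccccc1
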